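**Strategy**

1. Cuts: the styrene C=C of the caffeate (decarboxylative condensation) and the C11–O ester bond (malonic half-ester of (−)-drimenol); then C9–C11 back to a C9 ketone; then ring A at C3–C4 (radical closure), C1–C10 and C10–CH3 (two enolate alkylations).
2. Enabling feature: ring B (C5–C10) with the C8 methyl, the C7=C8 alkene, an oxygen at C9 and the carbon that becomes C4 is, atom for atom, (R)-carvone. The isopropenyl carbon already carries both C4 methyl carbons and lacks only one hydrogen and the C3–C4 bond, so hydrogen-atom transfer makes it the tertiary radical that closes ring A onto a 2-sulfonylallyl arm on C10.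
3. Forward order: ring B is bought; C10 is made quaternary (methyl, then 2-(phenylsulfonyl)allyl); ring A closes by 6-endo radical addition; C11 is added by methylenation and hydroboration; the sulfone is removed; the malonate is attached and the arene is joined last.
4. Stereochemistry: C5 is the carvone stereocentre and is never touched. C10 comes from alkylation anti to the isopropenyl group, which fixes the trans ring fusion. C9 comes from hydroboration on the α face, away from the axial C10 methyl. The E alkene comes from the Doebner decarboxylation.

Key step: step 5

Assumption: the configuration at C6 of 3 and at the sulfonyl-bearing carbon (drimane C2) of 9–12 is left undefined, since both centres are erased later (steps 4 and 8); LDA is taken as the commercial solution.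

**Route**

Step 1
Reactants: 1 (R)-(−)-carvone
Product: 3 6-methylcarvone (both C6 epimers), via carvone lithium dienolate 2 (not isolated)
Conditions: LDA (1.05 equiv), THF, −78 °C; MeI, −78 → 0 °C
Reagents that add atoms: iodomethane CI
Why: Kinetic α′-enolate alkylation: LDA removes the C6 proton of the enone faster than any γ-proton and the cross-conjugated lithium enolate is C-methylated; the new C6 centre forms as an epimer mixture, which does not matter because step 4 makes this carbon planar again.

Step 2
Reactants: 4 phenyl vinyl sulfone
Product: 5 2-(phenylsulfonyl)prop-2-en-1-ol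
Conditions: aq. CH2O (37 %), DABCO (0.5 equiv), 1,4-dioxane/H2O, rt
Reagents that add atoms: formaldehyde C=O
Why: Morita–Baylis–Hillman reaction: DABCO adds to the vinyl sulfone, the α-sulfonyl carbanion is trapped by formaldehyde and loss of the amine restores the alkene, a known α-hydroxymethylation of aryl vinyl sulfones; no stereocentre is formed.

Step 3
Reactants: 5 2-(phenylsulfonyl)prop-2-en-1-ol
Product: 6 2-(phenylsulfonyl)allyl bromide [3-bromo-2-(phenylsulfonyl)prop-1-ene]
Conditions: PBr3 (0.4 equiv), Et2O, 0 °C → rt
Reagents that add atoms: phosphorus tribromide BrP(Br)Br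
Why: Standard PBr3 conversion of a Baylis–Hillman-type primary allylic alcohol into the bromide; SN2 and SN2′ displacement of the phosphite give the same product, so no regiochemical issue arises.

Step 4
Reactants: 3 6-methylcarvone; 6 2-(phenylsulfonyl)allyl bromide
Product: 8 (5S,6S)-2,6-dimethyl-6-[2-(phenylsulfonyl)prop-2-en-1-yl]-5-(prop-1-en-2-yl)cyclohex-2-en-1-one, via 6-methylcarvone lithium enolate 7 (not isolated)
Conditions: LDA (1.1 equiv), THF, −78 → −20 °C; DMPU, then 6 (1.2 equiv), −78 → −40 °C
Reagents that add atoms: none
Why: Enolate alkylation by addition–elimination (SN2′): the fully substituted enolate attacks the CH2 terminus of the Michael acceptor and bromide is expelled; as in the known second alkylations of 6-alkylcarvones, the electrophile enters on the face opposite the neighbouring isopropenyl group, so the new quaternary centre (future C10) carries the sulfonylallyl arm trans and the methyl cis to the isopropenyl group.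

Step 5
Reactants: 8 the sulfonylallyl carvone from step 4
Product: 9 (4aS,8aS)-2,5,5,8a-tetramethyl-7-(phenylsulfonyl)-4a,5,6,7,8,8a-hexahydronaphthalen-1(4H)-one [2ξ-(phenylsulfonyl)-11-nordrim-7-en-9-one]
Conditions: Fe(acac)3 (30 mol %), PhSiH3 (2.5 equiv), EtOH/(CH2OH)2 5:1, 0.02 M, 60 °C, Ar
Reagents that add atoms: none
Why: An iron hydride formed from Fe(acac)3 and the silane should transfer a hydrogen atom to the CH2 of the isopropenyl group (Markovnikov sense), giving a nucleophilic tertiary radical at the future C4; this adds to the unsubstituted terminus (future C3) of the electron-poor vinyl sulfone, and the resulting α-sulfonyl radical is reduced by iron(II) and protonated by ethanol. The closest known reaction type is the iron-catalysed hydrogen-atom-transfer reductive olefin coupling (Giese-type addition of alkene-derived tertiary radicals to vinyl sulfones and enones), including its intramolecular decalin-forming cases. Ring A closes in the 6-endo-trig mode through a chair-like transition state; 5-exo closure is disfavoured twice over, since it would create two adjacent quaternary carbons and an unstabilised primary radical. The only new stereocentre is the sulfonyl-bearing C2, which is not controlled and need not be because step 8 removes it; the trans ring fusion is inherited from the trans C5/C10 arms fixed in step 4. The step needs hydrogen-atom transfer to the isopropenyl group rather than to the enone or vinyl sulfone, which alkene electronics secure (only the isopropenyl alkene is electron-neutral), and ring closure faster than radical quenching, which the matched nucleophilic radical/electrophilic alkene pair secures. Closure onto the enone is impossible because it would have to form a cyclobutane.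

Step 6
Reactants: 9 2ξ-(phenylsulfonyl)-11-nordrim-7-en-9-one
Product: 10 2ξ-(phenylsulfonyl)drima-7,9(11)-diene
Conditions: Cp2TiMe2 (3 equiv), toluene/THF, 70 °C, dark
Reagents that add atoms: dimethyltitanocene C[Ti](C)(C1C=CC=C1)C1C=CC=C1
Why: Petasis methylenation: thermally generated titanocene methylidene adds [2+2] to the carbonyl and cycloreverts to the alkene, driven by Ti=O formation; the reagent is non-basic, so neither the α-sulfonyl C–H nor the γ-protons of the enone interfere, and it is known to methylenate hindered and conjugated ketones at the carbonyl only.

Step 7
Reactants: 10 2ξ-(phenylsulfonyl)drima-7,9(11)-diene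
Product: 12 2ξ-(phenylsulfonyl)drimenol, via B-alkyl-9-BBN adduct 11 (not isolated)
Conditions: 9-BBN (1.5 equiv), THF, 0 °C → rt; then aq. NaOH, 30 % H2O2, 0 °C → rt
Reagents that add atoms: hydrogen peroxide OO
Why: Hydroboration–oxidation: 9-BBN reacts with the 1,1-disubstituted exocyclic alkene far faster than with the trisubstituted ring alkene and places boron on terminal C11; hydrogen is delivered to C9 on the α face, away from the axial methyl on adjacent C10, so C11 ends up β and equatorial (9S), and alkaline peroxide replaces boron by OH with retention.

Step 8
Reactants: 12 2ξ-(phenylsulfonyl)drimenol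
Product: 13 (−)-drimenol
Conditions: 6 % Na(Hg), Na2HPO4, MeOH/THF, −20 °C → rt
Reagents that add atoms: none
Why: Reductive desulfonylation by electron transfer: the sulfone radical anion fragments to benzenesulfinate and a secondary alkyl radical that is reduced and protonated; the buffer prevents a strongly basic medium, the isolated trisubstituted alkene and the alcohol are inert, and the undefined C2 centre disappears.

Step 9
Reactants: 13 (−)-drimenol; 14 Meldrum's acid
Product: 15 drimenyl hydrogen malonate
Conditions: toluene, 110 °C
Reagents that add atoms: none
Why: Alcoholysis of Meldrum's acid: the primary alcohol opens the cyclic acylal at one carbonyl and acetone is lost, which gives the malonic half-ester under neutral conditions without a coupling agent and without risk to the alkene or the C9 centre.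

Step 10
Reactants: 15 drimenyl hydrogen malonate; 16 3,4-dihydroxybenzaldehyde
Product: 18 drimenyl (E)-caffeate (target), via arylidenemalonic half-ester 17 (not isolated)
Conditions: pyridine, piperidine (0.1 equiv), Ar, rt → 60 °C
Reagents that add atoms: none
Why: Knoevenagel–Doebner condensation: the aldehyde (as its piperidine iminium) condenses with the half-ester and the arylidenemalonic acid loses CO2 in pyridine to give the thermodynamically preferred E-cinnamate; the condensation is established for 3,4-dihydroxybenzaldehyde with free hydroxyl groups, and no stereocentre is touched.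

**Compound list**

1 | (R)-(−)-carvone | CC1=CC[C@H](CC1=O)C(C)=C | starting material
2 | carvone lithium dienolate (C1=C6 enolate) | CC1=CC[C@@H](C(C)=C)C=C1O[Li] | intermediate
3 | 6-methylcarvone, (5R)-2,6-dimethyl-5-(prop-1-en-2-yl)cyclohex-2-en-1-one, C6 epimer mixture | CC1=CC[C@@H](C(C)=C)C(C)C1=O | intermediate
4 | phenyl vinyl sulfone | C=CS(=O)(=O)c1ccccc1 | starting material
5 | 2-(phenylsulfonyl)prop-2-en-1-ol | C=C(CO)S(=O)(=O)c1ccccc1 | intermediate
6 | 2-(phenylsulfonyl)allyl bromide | C=C(CBr)S(=O)(=O)c1ccccc1 | intermediate
7 | 6-methylcarvone lithium enolate | CC1=CC[C@@H](C(C)=C)C(C)=C1O[Li] | intermediate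
8 | (5S,6S)-2,6-dimethyl-6-[2-(phenylsulfonyl)prop-2-en-1-yl]-5-(prop-1-en-2-yl)cyclohex-2-en-1-one | CC1=CC[C@@H](C(C)=C)[C@](C)(CC(=C)S(=O)(=O)c2ccccc2)C1=O | intermediate
9 | 2ξ-(phenylsulfonyl)-11-nordrim-7-en-9-one (trans-fused) | CC1=CC[C@H]2C(C)(C)CC(S(=O)(=O)c3ccccc3)C[C@]2(C)C1=O | intermediate
10 | 2ξ-(phenylsulfonyl)drima-7,9(11)-diene | CC1=CC[C@H]2C(C)(C)CC(S(=O)(=O)c3ccccc3)C[C@]2(C)C1=C | intermediate
11 | B-[2ξ-(phenylsulfonyl)drim-7-en-11-yl]-9-borabicyclo[3.3.1]nonane | CC1=CC[C@H]2C(C)(C)CC(S(=O)(=O)c3ccccc3)C[C@]2(C)[C@H]1CB1C2CCCC1CCC2 | intermediate
12 | 2ξ-(phenylsulfonyl)drimenol | CC1=CC[C@H]2C(C)(C)CC(S(=O)(=O)c3ccccc3)C[C@]2(C)[C@H]1CO | intermediate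
13 | (−)-drimenol, (5S,9S,10S)-drim-7-en-11-ol | CC1=CC[C@H]2C(C)(C)CCC[C@]2(C)[C@H]1CO | intermediate
14 | Meldrum's acid | CC1(C)OC(=O)CC(=O)O1 | starting material
15 | drimenyl hydrogen malonate | CC1=CC[C@H]2C(C)(C)CCC[C@]2(C)[C@H]1COC(=O)CC(=O)O | intermediate
16 | 3,4-dihydroxybenzaldehyde | O=Cc1ccc(O)c(O)c1 | starting material
17 | drimenyl hydrogen 2-(3,4-dihydroxybenzylidene)malonate | CC1=CC[C@H]2C(C)(C)CCC[C@]2(C)[C@H]1COC(=O)C(=Cc1ccc(O)c(O)c1)C(=O)O | intermediate
18 | drimenyl (E)-caffeate | CC1=CC[C@H]2C(C)(C)CCC[C@]2(C)[C@H]1COC(=O)/C=C/c1ccc(O)c(O)c1 | target

**Step count and risks**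

Total: 10 steps. Longest linear sequence: 9 steps (from 4 through steps 2–10); 8 steps from carvone.

Steps most likely to fail:

Step 5. The tertiary radical may be quenched by a second hydrogen atom before it closes, because the ring conformer with both arms equatorial is probably not the resting one, or the iron hydride may reduce the vinyl sulfone directly. Either way the result would be hydrogenation instead of ring closure. The fallback separates radical generation from hydride delivery. Setting out from 8, Markovnikov hydrobromination of the isopropenyl group (HBr in AcOH, 0 °C, the classical carvone hydrobromide reaction) should give the tertiary bromide F1. Slow addition of Bu3SnH with AIBN in refluxing benzene then forms the same C4 radical by bromine abstraction at low hydride concentration, which leaves time for the 6-endo closure. The route is rejoined at 9.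

Step 6. The carbonyl olefination may be too slow, because C9 is conjugated and sits between quaternary C10 and the methyl-bearing C8, so that decay of the titanium reagent outruns methylenation. The fallback is a two-stage Peterson olefination. Setting out from 9, excess Me3SiCH2Li with anhydrous CeCl3 in THF at −78 °C (one equivalent allowed for the α-sulfonyl C–H) should add to the carbonyl to give the β-hydroxysilane F2. KH in THF then effects syn elimination, and the route is rejoined at 10.

Step 7. Hydride delivery to C9 may show poor facial selectivity, or the borane may add across the conjugated diene or to the ring alkene. The fallback sets C9 by displacement instead of addition and bypasses the diene. Setting out from 9, Corey–Chaykovsky epoxidation with dimethylsulfonium methylide (Me3SI, KHMDS, THF, −10 °C → rt) should deliver CH2 axially on the α face to give the spiro vinyl oxirane F3 with oxygen on the β face. Palladium-catalysed formate hydrogenolysis (Pd2(dba)3, n-Bu3P, HCO2H/Et3N, dioxane, rt), known to turn alkenyl oxiranes into homoallylic alcohols with hydride entering the oxirane carbon with inversion, should then place H on C9 α and leave CH2OH β. The route is rejoined at 12.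

**Further compounds**

F1 | step 5 | (5R,6S)-5-(2-bromopropan-2-yl)-2,6-dimethyl-6-[2-(phenylsulfonyl)prop-2-en-1-yl]cyclohex-2-en-1-one | CC1=CC[C@@H](C(C)(C)Br)[C@](C)(CC(=C)S(=O)(=O)c2ccccc2)C1=O
F2 | step 6 | 2ξ-(phenylsulfonyl)-9-[(trimethylsilyl)methyl]-11-nordrim-7-en-9-ol | CC1=CC[C@H]2C(C)(C)CC(S(=O)(=O)c3ccccc3)C[C@]2(C)C1(O)C[Si](C)(C)C
F3 | step 7 | 9β,11-epoxy-2ξ-(phenylsulfonyl)drim-7-ene (spiro-oxirane at C9) | CC1=CC[C@H]2C(C)(C)CC(S(=O)(=O)c3ccccc3)C[C@]2(C)[C@]13CO3
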